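Target costs one coupling partner and over-reaction product costs two, while each second product costs one from the same charge.

in all of them: coupling partner 14.4 mM; free catalyst 0.14 mM

| run | starting material | second substrate | remark | time |
|---|---|---|---|---|
| dusk | 8 mM | 16 mM | run made earlier |  |
| noon | 32 mM | 16 mM | run made earlier |  |
| flask | 16 mM | 16.0 mM |  | 3.0 d |

| run | time / d | starting material / % | target / % |
|---|---|---|---|
| dusk | 0.625 | 70.2 | 11.0 |
| dusk | 1.25 | 70.8 | 11.1 |
| dusk | 1.67 | 71.3 | 11.6 |
| dusk | 2.50 | 69.8 | 11.1 |
| noon | 0.333 | 83.7 | 9.3 |
| noon | 0.833 | 83.6 | 9.2 |
| noon | 1.67 | 83.0 | 9.2 |
| noon | 2.50 | 83.8 | 9.2 |

(readings scatter by 0.5 percentage points)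

1. conversion of starting material at 3.0 d
2. amount of target at 3.0 d, in percent of the starting material charged

- the numbers in the tables scatter with a standard deviation of 0.5 percentage points
- on the list of suspects stand: starting material + free catalyst <-> catalyst intermediate A; coupling partner + catalyst intermediate A -> free catalyst + target; second substrate + free catalyst <-> catalyst intermediate B; coupling partner + catalyst intermediate B -> free catalyst + second product; coupling partner + free catalyst + target -> free catalyst + over-reaction product

The readings stand flat, so we treat the 14.4 mM of coupling partner, the limiting reagent, as a budget to be shared out. The dusk readings average 70.5% starting material with 11.2% target. The noon readings average 83.5% with 9.22%. We book what the budget has left to second product, and that gives our estimate of the second substrate remaining.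

Now follow one molecule of each substrate to the fork. The ratio defined next reads 0.323 from the dusk readings and 0.325 from the noon readings. We carry their mean, 0.324, as the selectivity factor: the logarithm of the fraction of starting material left over the logarithm of the fraction of second substrate left.

The flask's 16 mM of starting material is the geometric mean of the two run charges, so geometric means of their losses and targets give a first guess, with target at 10.2%. By this estimate the flask's budget leaves 8.97 mM for second product, and the selectivity factor turns that into a conversion of 23.4%.

The forecast gave a conversion of 22.8% and target at 10.6%, opening with “The runs plateau early”. The flask gives a conversion of 23.0% and target at 10.7%, so our target figure is lower by 0.5 percentage points.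

    starting material + free catalyst ⇌ catalyst intermediate A (K = 75.1 M⁻¹, k = 5500 M⁻¹ h⁻¹)
    coupling partner + catalyst intermediate A → free catalyst + target (k = 2290 M⁻¹ h⁻¹)
    second substrate + free catalyst ⇌ catalyst intermediate B (K = 300 M⁻¹, k = 3730 M⁻¹ h⁻¹)
    coupling partner + catalyst intermediate B → free catalyst + second product (k = 4750 M⁻¹ h⁻¹)
    coupling partner + free catalyst + target → free catalyst + over-reaction product (k = 9.72 × 10⁵ M⁻² h⁻¹)

At 3.00 d the flask holds, unbound, 0% of its charged coupling partner and 45% of its charged second substrate. Raised to the selectivity factor, that second substrate figure gives 77.2% starting material, and the flask holds 77%. In the neighbour flask, charged with 9.6 mM of second substrate, coupling partner also stands at 0%. Its second substrate stands at 32%, and the same power gives 69.1% starting material. The neighbour flask holds 70%.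

The runs stem from a simulated flask with constants of no real substance, and the scatter is random.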